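## The problem

Compound 30 is a heptamer of polyhydroxybenzene rings (A to G in the order of the SMILES string) held together only by six diaryl ether bonds, with seventeen free phenols and no carbon–carbon bond between rings. It is achiral, so there is no stereocentre to set and none that could direct another; the only stereocentres on the way are transient and racemic. All six ethers have the same sense: the oxygen sits on a carbon flanked by two oxygenated carbons (A-C1, B-C4, C-C4, D-C6, E-C4, F-C4) and is bonded to C1 of the next ring. Every ether therefore has to be made from a hindered, electron-rich phenoxide, and no ring is electron-poor enough for nucleophilic aromatic substitution. Rings B, C, E and F are the same para-linked 2,6-dioxygenated unit and A and G are end caps. Ring D is the exception: it is ortho-linked (D-C1 and D-C6 are adjacent) and bears oxygen on five adjacent carbons. The free polyphenol, with the pyrogallol ring G and the 1,2,3-triol of ring D, is oxidised readily by air in base and by copper salts, so every phenol must stay masked until the last step, behind a group that one acidic operation removes without breaking aryl–O–aryl bonds. The feature that opens the way is that D-C3 to D-C6 are four contiguous oxygenated carbons, like the four carbons of a squaric ester, while D-C1 and D-C2 form a two-carbon unit carrying only the ring C oxygen. Joining D-C6 to D-C1 closes ring D and leaves the D-C6 oxygen as its only free hydroxyl.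

## Retrosynthesis

**30 from 28.** The seventeen O–CH3 bonds of heptadecamethyl ether 28 are cut first, because unmasking must be the last operation. Methyl is preferred to benzyl or silyl: it is already present in every cheap building block (1, 4, 13, 22) and survives organolithiums, copper and base at 110 °C and the 138 °C of the key step. It leaves in one Lewis-acid step (through borate 29) that does not touch diaryl ethers. The forward reaction must be exhaustive and run without air.

**28 from 21 and 27.** The D-C6 oxygen to E-C1 bond is cut, dividing the heptamer into tetramer phenol 21 and trimer bromide 27 of similar size. The neighbouring cuts would bury ring D inside a fragment or make one of its flanked carbons the electrophile. This cut uses ring D as the nucleophile and the unhindered E-C1 as the electrophile. The forward step is a CuI-catalysed arylation of a di-ortho-substituted phenol, the reaction type used for the other ethers of the ABC half.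

**21 from 18 (key).** Ring D is opened across the D-C6 to D-C1 bond, back through dienone 20 and dienylketene 19 to cyclobutenone 18. Oxygenating a preformed arene would have to place five oxygens and tell them apart. The squarate instead delivers four of them already differentiated: two enol methyl ethers, a tertiary methyl ether (D-C3) and the carbonyl that becomes the single free hydroxyl (D-C6). A silyl ether on the tertiary oxygen was weighed and set aside, since an aryl silyl ether in 21 would not survive K3PO4 in DMSO at 110 °C; a methyl ether does and leaves with the others. The forward reaction needs outward rotation of the methoxy group and ring closure faster than interception of the ketene.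

**18 from 17, and 17 from 12 and 13.** The Z-alkene is traced to alkyne 17 by syn semihydrogenation. The bond between the squarate carbonyl carbon and the alkyne is then cut, giving acetylide 15 and dimethyl squarate 13, with alkoxide 16 methylated in the flask. The acetylide is preferred to a 2-aryloxyvinyl organometallic, which can lose phenoxide by β-elimination and whose halide precursor would need molecular bromine beside three polymethoxyarenes. Acetylide 15 comes from dichlorovinyl ether 12 through chloroalkyne 14, and 12 from phenol 9 and trichloroethylene 10 through dichloroacetylene 11. All six carbons of ring D thus come from two commodity chemicals.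

**9 from 3 and two molecules of 5.** The two para ethers of 9 are cut in turn. Each is formed from a head phenol and bromide 5, whose own head oxygen is benzyl-protected; hydrogenolysis (6 to 7, 8 to 9) exposes the next head. Phenol 3 comes from aldehyde 1 through formate 2, and 5 from 4. This direction puts every C–Br bond on an unhindered carbon.

**27 from 26 and 4; 26 from 23; 23 from 22 and 4.** The EFG half must end in a tail bromide, so the direction of growth is reversed. The phenol partner 4 carries the bromide and the aryl partner is a boronic acid (22, then 26), joined oxidatively under conditions that leave C–Br alone. Bromide 23 becomes boronic acid 26 through 24 and 25, so 27 needs three steps from two commercial compounds.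

## Roads not taken

**Alternative 1:** The four para ether bonds of the two trimers are cut at once, each trimer going back to three molecules of syringic acid A2. In the forward step laccase under air (or a carbon anode) oxidises A2 to phenoxyl radicals; each oxygen bonds to the carboxyl-bearing para carbon of the next unit with loss of CO2, giving trimer acid A1.
- Merits: two C–O bonds per operation, no halide, no copper and no protecting-group steps. The head-to-tail sense and the 2,6-dimethoxy pattern are exactly those of rings B, C, E and F. In step count to a trimer skeleton this road is clearly better than the six steps to 9 and the three to 27.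
- Weak points: the coupling is a step-growth radical process, so A1 must be separated from dimer, tetramer and polymer. The carboxyl tail of A1 is also on the wrong atom twice. In the ABC series it sits where ring A needs its para oxygen, and in the EFG series on E-C1, which has to end as an aryl ether carbon. Each needs a multi-step exchange of carboxyl for oxygen or halogen. Ring D, ortho-linked and pentaoxygenated, is not addressed at all.
- Comparison: the chosen plan sets defined chain length, a tail bromide in 27 that is ready for the union, and a construction of ring D against the shorter trimer assembly.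

**Alternative 2:** Ring E is cut into a two-carbon and a four-carbon piece: the ethynyl ether A5 of the ABCD phenol and the 4-aryloxy-3-ethoxycyclobutenone A4 carrying rings F and G. On heating, A4 would open to a vinylketene, add to the alkyne of A5, and pass through a second ring opening and a 6π closure to the heptamer A3, whose ring E carries one free hydroxyl and one ethyl ether.
- Merits: the two halves are joined while a ring is made. The D-C6 oxygen is attached as an ynol ether by the chemistry of step 7, so the hindered diaryl ether coupling of step 14 would be avoided. In that respect this road is better.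
- Weak points: A5 is the ethynyl ether of phenol 21, so ring D still has to be made first and the road can only follow the chosen key step, not replace it. A4 is a cyclobutenone type without close precedent. The cascade is bimolecular between two advanced fragments at high temperature, where ketene dimerisation and the regiochemistry of the cycloaddition are open. Ring E is otherwise a commodity ring, present in 4.
- Comparison: the chosen plan pays for the harder union in step 14 with simple, symmetrical partners and keeps the ring-forming chemistry for the one ring that cannot be bought.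

**Alternative 3:** Ring A is cut between its aryloxy-bearing carbon and a neighbouring hydroxyl carbon, giving the methyl 6-aryloxy-3,5-dioxohexanoate A7, whose aryloxy group is the whole B-to-G hexamer. Base would make the aryloxy-bearing carbon attack the ester carbonyl to give A6, with ring A as a free phloroglucinol.
- Merits: the step is biomimetic, ring A arrives without protecting groups, and the A–O–B ether is present before the ring exists, so one hindered coupling is spared.
- Weak points: the carbon that must attack is the least acidic of the three methylene groups, and 3,5-dioxo esters prefer to close through oxygen to 4-hydroxy-2-pyrones. The step would be run on the most valuable intermediate. It leaves ring D and the other five ethers unsolved, and fourteen methyl ethers must still be cleaved from A6.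
- Comparison: the chosen plan makes ring A from 1 in one step and spends its ring-forming step on ring D; alternative 3 offers only three fewer ethers to cleave.

Key step: step 10

Remark: "ABC-oxy" denotes the aryloxy group of phenol 9, 4-[2,6-dimethoxy-4-(2,4,6-trimethoxyphenoxy)phenoxy]-2,6-dimethoxyphenoxy.

Assumption: cyclobutenones 16 to 18 and dienone 20 are carried as racemates, because their single stereocentre disappears when ring D aromatises and the target is achiral.

## Route

Step 1
Reactants: 1 2,4,6-trimethoxybenzaldehyde
Product: 3 2,4,6-trimethoxyphenol, via 2,4,6-trimethoxyphenyl formate 2 (not isolated)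
Conditions: mCPBA, CH2Cl2, 0 °C to rt; then K2CO3 (cat.), MeOH, rt
Reagents that add atoms: mCPBA, OOC(=O)c1cccc(Cl)c1
Why: Dakin-type Baeyer–Villiger oxidation; the electron-rich aryl group migrates in preference to hydride to give formate 2, which catalytic methanolysis cleaves to the phenol.

Step 2
Reactants: 4 4-bromo-2,6-dimethoxyphenol
Product: 5 2-(benzyloxy)-5-bromo-1,3-dimethoxybenzene
Conditions: BnBr, K2CO3, DMF, rt
Reagents that add atoms: benzyl bromide, BrCc1ccccc1
Why: Williamson etherification of the phenoxide; benzyl survives the copper couplings and is later removed by hydrogenolysis without touching methyl or diaryl ethers.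

Step 3
Reactants: 3 2,4,6-trimethoxyphenol; 5 2-(benzyloxy)-5-bromo-1,3-dimethoxybenzene
Product: 6 AB benzyl ether 2-(benzyloxy)-1,3-dimethoxy-5-(2,4,6-trimethoxyphenoxy)benzene
Conditions: CuI (10 mol%), picolinic acid (20 mol%), K3PO4, DMSO, 100 °C, Ar
Reagents that add atoms: none
Why: Ullmann diaryl ether synthesis under ligand-accelerated CuI catalysis; the picolinic acid and K3PO4 system in DMSO is the one established for di-ortho-substituted phenols, and the C–Br carbon of 5 has no ortho substituent.

Step 4
Reactants: 6 AB benzyl ether
Product: 7 AB phenol 2,6-dimethoxy-4-(2,4,6-trimethoxyphenoxy)phenol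
Conditions: H2 (1 atm), Pd/C, EtOAc/MeOH, rt
Reagents that add atoms: none
Why: Hydrogenolysis of the aryl benzyl ether over Pd/C; aryl methyl ethers and diaryl ethers are inert under these conditions.

Step 5
Reactants: 7 AB phenol; 5 2-(benzyloxy)-5-bromo-1,3-dimethoxybenzene
Product: 8 ABC benzyl ether 2-(benzyloxy)-5-[2,6-dimethoxy-4-(2,4,6-trimethoxyphenoxy)phenoxy]-1,3-dimethoxybenzene
Conditions: CuI (10 mol%), picolinic acid (20 mol%), K3PO4, DMSO, 100 °C, Ar
Reagents that add atoms: none
Why: Second Ullmann diaryl ether synthesis of the same type as step 3; phenol 7 has the same 2,6-dimethoxy environment as 3 and the same bromide is used.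

Step 6
Reactants: 8 ABC benzyl ether
Product: 9 ABC phenol 4-[2,6-dimethoxy-4-(2,4,6-trimethoxyphenoxy)phenoxy]-2,6-dimethoxyphenol
Conditions: H2 (1 atm), Pd/C, EtOAc/MeOH, rt
Reagents that add atoms: none
Why: Hydrogenolysis as in step 4 frees the head phenol of ring C.

Step 7
Reactants: 9 ABC phenol; 10 trichloroethylene
Product: 12 (E)-1,2-dichloro-1-(ABC-oxy)ethene, via dichloroacetylene 11 (not isolated)
Conditions: K2CO3, DMF, 70 °C
Reagents that add atoms: none
Why: Base-induced loss of HCl from 10 gives dichloroacetylene, to which the phenoxide adds anti; protonation gives the (E)-1,2-dichlorovinyl ether, the standard entry to aryl ynol ethers, and no electrophilic halogen meets the polymethoxyarenes.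

Step 8
Reactants: 12 (E)-1,2-dichloro-1-(ABC-oxy)ethene; 13 dimethyl squarate
Product: 17 racemic 4-[(ABC-oxy)ethynyl]-2,3,4-trimethoxycyclobut-2-en-1-one, via chloroethynyl ether 14 (not isolated), via lithium acetylide 15 (not isolated), via lithium alkoxide 16 (not isolated)
Conditions: n-BuLi (2.1 equiv), THF, −78 to −40 °C; then add to 13, THF, −78 °C; then MeOTf, −78 to 0 °C
Reagents that add atoms: methyl trifluoromethanesulfonate, COS(=O)(=O)C(F)(F)F
Why: Deprotonation and loss of chloride give chloroalkyne 14, and chlorine–lithium exchange gives acetylide 15; 1,2-addition of a lithium acetylide to one carbonyl of dimethyl squarate at −78 °C is the standard opening move of squarate chemistry, and alkoxide 16 is O-methylated in the flask. The new stereocentre is formed racemic and is destroyed in step 10.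

Step 9
Reactants: 17 racemic 4-[(ABC-oxy)ethynyl]-2,3,4-trimethoxycyclobut-2-en-1-one
Product: 18 racemic 4-[(Z)-2-(ABC-oxy)ethenyl]-2,3,4-trimethoxycyclobut-2-en-1-one
Conditions: H2 (1 atm), Pd/CaCO3 poisoned with Pb(OAc)2 (Lindlar catalyst), quinoline, EtOAc, rt
Reagents that add atoms: none
Why: Lindlar semihydrogenation adds both hydrogens syn from the catalyst surface and so gives the (Z)-enol ether; the tetrasubstituted vinylogous-ester double bond of the ring and the aryl ethers are not reduced, and at room temperature the cyclobutenone does not open.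

Step 10
Reactants: 18 racemic 4-[(Z)-2-(ABC-oxy)ethenyl]-2,3,4-trimethoxycyclobut-2-en-1-one
Product: 21 ABCD phenol 6-(ABC-oxy)-2,3,4-trimethoxyphenol, via dienylketene 19 (not isolated), via cyclohexa-2,4-dienone 20 (not isolated)
Conditions: p-xylene (degassed, 0.01 M), 138 °C, Ar
Reagents that add atoms: none
Why: Heating should cleave the C1–C4 bond of the cyclobutenone in a conrotatory 4π electrocyclic opening to dienylketene 19. The C4 methoxy group, a lone-pair donor, rotates outward, which places the aryloxyvinyl group on the same side of the new double bond as the ketene. A disrotatory 6π electrocyclisation then bonds the ketene carbon to the aryloxy-bearing vinyl carbon, forming the D-C6 to D-C1 bond and closing ring D as dienone 20; enolisation gives phenol 21 and removes the only stereocentre, so none has to be controlled. The closest known reaction type is the thermal ring expansion of 4-alkenyl-4-hydroxy or 4-alkoxy cyclobutenones made from squarates to hydroquinones and their monoethers. The step needs exclusive six-membered closure and a single free hydroxyl. The first is secured by the outward rotation of the methoxy group and by the two methoxy groups ortho to the ring C oxygen, which block attack of that ring on the ketene; the second by the tertiary methyl ether, which marks D-C3 and leaves D-C6 as the only phenol. The alkene geometry is not carried into the product, but the Z isomer puts the aryloxy group on the inner side of the closing terminus, so high dilution and exclusion of air and water are used to keep the ketene from being trapped.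

Step 11
Reactants: 22 3,4,5-trimethoxyphenylboronic acid; 4 4-bromo-2,6-dimethoxyphenol
Product: 23 FG bromide 5-bromo-1,3-dimethoxy-2-(3,4,5-trimethoxyphenoxy)benzene
Conditions: Cu(OAc)2 (2 equiv), pyridine, 4 Å MS, CH2Cl2, rt
Reagents that add atoms: none
Why: Chan–Lam coupling; the aryl group passes from boron to divalent copper, and C–O reductive elimination from a trivalent copper aryl phenoxide occurs at room temperature. Di-ortho-substituted phenols are accepted and the aryl bromide of 4 is inert, so the phenol partner can carry the handle for the next operation.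

Step 12
Reactants: 23 FG bromide
Product: 26 FG boronic acid [3,5-dimethoxy-4-(3,4,5-trimethoxyphenoxy)phenyl]boronic acid, via aryllithium 24 (not isolated), via lithium aryltriisopropoxyborate 25 (not isolated)
Conditions: n-BuLi, THF, −78 °C; B(Oi-Pr)3, −78 °C to rt; then 1 M HCl
Reagents that add atoms: triisopropyl borate, CC(C)OB(OC(C)C)OC(C)C; water, O
Why: Bromine–lithium exchange at −78 °C is faster than ortho-lithiation beside the methoxy groups; borate trapping and acidic hydrolysis give the boronic acid.

Step 13
Reactants: 26 FG boronic acid; 4 4-bromo-2,6-dimethoxyphenol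
Product: 27 EFG bromide 5-bromo-2-[3,5-dimethoxy-4-(3,4,5-trimethoxyphenoxy)phenoxy]-1,3-dimethoxybenzene
Conditions: Cu(OAc)2 (2 equiv), pyridine, 4 Å MS, CH2Cl2, rt
Reagents that add atoms: none
Why: Second Chan–Lam coupling of the same type as step 11; the bromide on E-C1 is again untouched and is the electrophilic site for step 14.

Step 14
Reactants: 21 ABCD phenol; 27 EFG bromide
Product: 28 heptadecamethyl ether of the target
Conditions: CuI (20 mol%), picolinic acid (40 mol%), K3PO4, DMSO, 110 °C, Ar
Reagents that add atoms: none
Why: Ullmann diaryl ether synthesis as in steps 3 and 5; the C–Br carbon E-C1 has no ortho substituent, all other oxygens are methyl ethers, and the 2-aryloxyphenoxide cannot scramble by Smiles rearrangement because ring C is electron-rich.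

Step 15
Reactants: 28 heptadecamethyl ether of the target
Product: 30 CNP0304148.0, via heptadecakis(dibromoboryl) ether 29 (not isolated)
Conditions: BBr3 (excess), CH2Cl2, −78 °C to rt; then H2O, 0 °C, Ar
Reagents that add atoms: none
Why: Lewis-acid demethylation; BBr3 coordinates each methyl ether oxygen and bromide attacks the methyl carbon, while diaryl ether C–O bonds have no sp3 carbon and are not cleaved. Hydrolysis of the aryl borates (idealised as 29) should free the polyphenol, which is handled under argon and purified on Sephadex LH-20 or reversed phase.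

## Compound list

1 | 2,4,6-trimethoxybenzaldehyde | COc1cc(OC)c(C=O)c(OC)c1 | starting material
2 | 2,4,6-trimethoxyphenyl formate | COc1cc(OC)c(OC=O)c(OC)c1 | intermediate
3 | 2,4,6-trimethoxyphenol | COc1cc(OC)c(O)c(OC)c1 | intermediate
4 | 4-bromo-2,6-dimethoxyphenol | COc1cc(Br)cc(OC)c1O | starting material
5 | 2-(benzyloxy)-5-bromo-1,3-dimethoxybenzene | COc1cc(Br)cc(OC)c1OCc1ccccc1 | intermediate
6 | AB benzyl ether, 2-(benzyloxy)-1,3-dimethoxy-5-(2,4,6-trimethoxyphenoxy)benzene | COc1cc(OC)c(Oc2cc(OC)c(OCc3ccccc3)c(OC)c2)c(OC)c1 | intermediate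
7 | AB phenol, 2,6-dimethoxy-4-(2,4,6-trimethoxyphenoxy)phenol | COc1cc(OC)c(Oc2cc(OC)c(O)c(OC)c2)c(OC)c1 | intermediate
8 | ABC benzyl ether, 2-(benzyloxy)-5-[2,6-dimethoxy-4-(2,4,6-trimethoxyphenoxy)phenoxy]-1,3-dimethoxybenzene | COc1cc(OC)c(Oc2cc(OC)c(Oc3cc(OC)c(OCc4ccccc4)c(OC)c3)c(OC)c2)c(OC)c1 | intermediate
9 | ABC phenol, 4-[2,6-dimethoxy-4-(2,4,6-trimethoxyphenoxy)phenoxy]-2,6-dimethoxyphenol | COc1cc(OC)c(Oc2cc(OC)c(Oc3cc(OC)c(O)c(OC)c3)c(OC)c2)c(OC)c1 | intermediate
10 | trichloroethylene | ClC=C(Cl)Cl | starting material
11 | dichloroacetylene | ClC#CCl | intermediate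
12 | (E)-1,2-dichloro-1-(ABC-oxy)ethene | Cl/C=C(/Cl)Oc1c(OC)cc(Oc2c(OC)cc(Oc3c(OC)cc(OC)cc3OC)cc2OC)cc1OC | intermediate
13 | dimethyl squarate (3,4-dimethoxycyclobut-3-ene-1,2-dione) | COC1=C(OC)C(=O)C1=O | starting material
14 | ABC chloroethynyl ether, 1-chloro-2-(ABC-oxy)ethyne | ClC#COc1c(OC)cc(Oc2c(OC)cc(Oc3c(OC)cc(OC)cc3OC)cc2OC)cc1OC | intermediate
15 | lithium (ABC-oxy)acetylide | [Li]C#COc1c(OC)cc(Oc2c(OC)cc(Oc3c(OC)cc(OC)cc3OC)cc2OC)cc1OC | intermediate
16 | racemic lithium 1-[(ABC-oxy)ethynyl]-2,3-dimethoxy-4-oxocyclobut-2-en-1-olate | COC1=C(OC)C(O[Li])(C#COc2c(OC)cc(Oc3c(OC)cc(Oc4c(OC)cc(OC)cc4OC)cc3OC)cc2OC)C1=O | intermediate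
17 | racemic 4-[(ABC-oxy)ethynyl]-2,3,4-trimethoxycyclobut-2-en-1-one | COC1=C(OC)C(OC)(C#COc2c(OC)cc(Oc3c(OC)cc(Oc4c(OC)cc(OC)cc4OC)cc3OC)cc2OC)C1=O | intermediate
18 | racemic 4-[(Z)-2-(ABC-oxy)ethenyl]-2,3,4-trimethoxycyclobut-2-en-1-one | COC1=C(OC)C(OC)(/C=C\Oc2c(OC)cc(Oc3c(OC)cc(Oc4c(OC)cc(OC)cc4OC)cc3OC)cc2OC)C1=O | intermediate
19 | (3Z,5Z)-2,3,4-trimethoxy-6-(ABC-oxy)hexa-1,3,5-trien-1-one (dienylketene, vinyl group cis to the ketene) | O=C=C(OC)/C(OC)=C(OC)\C=C/Oc1c(OC)cc(Oc2c(OC)cc(Oc3c(OC)cc(OC)cc3OC)cc2OC)cc1OC | intermediate
20 | racemic 6-(ABC-oxy)-2,3,4-trimethoxycyclohexa-2,4-dien-1-one | O=C1C(Oc2c(OC)cc(Oc3c(OC)cc(Oc4c(OC)cc(OC)cc4OC)cc3OC)cc2OC)C=C(OC)C(OC)=C1OC | intermediate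
21 | ABCD phenol, 6-(ABC-oxy)-2,3,4-trimethoxyphenol | COc1cc(Oc2c(OC)cc(Oc3c(OC)cc(Oc4c(OC)cc(OC)cc4OC)cc3OC)cc2OC)c(O)c(OC)c1OC | intermediate
22 | 3,4,5-trimethoxyphenylboronic acid | COc1cc(B(O)O)cc(OC)c1OC | starting material
23 | FG bromide, 5-bromo-1,3-dimethoxy-2-(3,4,5-trimethoxyphenoxy)benzene | COc1cc(Oc2c(OC)cc(Br)cc2OC)cc(OC)c1OC | intermediate
24 | [3,5-dimethoxy-4-(3,4,5-trimethoxyphenoxy)phenyl]lithium | [Li]c1cc(OC)c(Oc2cc(OC)c(OC)c(OC)c2)c(OC)c1 | intermediate
25 | lithium [3,5-dimethoxy-4-(3,4,5-trimethoxyphenoxy)phenyl]triisopropoxyborate | [Li+].CC(C)O[B-](OC(C)C)(OC(C)C)c1cc(OC)c(Oc2cc(OC)c(OC)c(OC)c2)c(OC)c1 | intermediate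
26 | FG boronic acid, [3,5-dimethoxy-4-(3,4,5-trimethoxyphenoxy)phenyl]boronic acid | COc1cc(Oc2c(OC)cc(B(O)O)cc2OC)cc(OC)c1OC | intermediate
27 | EFG bromide, 5-bromo-2-[3,5-dimethoxy-4-(3,4,5-trimethoxyphenoxy)phenoxy]-1,3-dimethoxybenzene | COc1cc(Oc2c(OC)cc(Oc3c(OC)cc(Br)cc3OC)cc2OC)cc(OC)c1OC | intermediate
28 | heptadecamethyl ether of the target (all seventeen hydroxyls as OMe) | COc1cc(OC)c(Oc2cc(OC)c(Oc3cc(OC)c(Oc4cc(OC)c(OC)c(OC)c4Oc4cc(OC)c(Oc5cc(OC)c(Oc6cc(OC)c(OC)c(OC)c6)c(OC)c5)c(OC)c4)c(OC)c3)c(OC)c2)c(OC)c1 | intermediate
29 | heptadecakis(dibromoboryl) ether of the target (idealised aryl borate before hydrolysis) | BrB(Br)Oc1cc(OB(Br)Br)c(Oc2cc(OB(Br)Br)c(Oc3cc(OB(Br)Br)c(Oc4cc(OB(Br)Br)c(OB(Br)Br)c(OB(Br)Br)c4Oc4cc(OB(Br)Br)c(Oc5cc(OB(Br)Br)c(Oc6cc(OB(Br)Br)c(OB(Br)Br)c(OB(Br)Br)c6)c(OB(Br)Br)c5)c(OB(Br)Br)c4)c(OB(Br)Br)c3)c(OB(Br)Br)c2)c(OB(Br)Br)c1 | intermediate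
30 | CNP0304148.0 | Oc1cc(O)c(Oc2cc(O)c(Oc3cc(O)c(Oc4cc(O)c(O)c(O)c4Oc4cc(O)c(Oc5cc(O)c(Oc6cc(O)c(O)c(O)c6)c(O)c5)c(O)c4)c(O)c3)c(O)c2)c(O)c1 | target

## Step count and risks

Total: 15 steps. Longest linear sequence: 11 steps (1, 3, 4, 5, 6, 7, 8, 9, 10, 14, 15); step 2 and steps 11 to 13 are branches.

**Step 10 (key step).** The aryloxy group on the inner side of the closing terminus may slow the 6π closure. The dienylketene could then revert, dimerise, or be trapped by adventitious water or by the phenol already formed (ester formation). The fallback builds ring D from an arene instead; it sets out from 9 and returns at 21. Rieche formylation (Cl2CHOMe, TiCl4) of 5-bromo-1,2,3-trimethoxybenzene F1 should give 6-bromo-2,3,4-trimethoxybenzaldehyde F2. CuI and picolinic acid coupling of 9 with F2, whose ortho formyl group assists the copper insertion, gives the ABCD aldehyde F3. Dakin oxidation with mCPBA, through the ABCD formate F4 and methanolysis, gives 21.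

**Step 14.** C–O bond formation at a phenoxide flanked by an aryloxy and a methoxy group may be slow. Reduction of the C–Br bond of 27 and copper-mediated oxidation of the electron-rich phenoxide could then outrun the coupling. The fallback changes the electrophile and the bond-forming manifold; it sets out from 27 (with 21) and returns at 28. Bromine–lithium exchange, borate quench and hydrolysis as in step 12 convert 27 into the EFG boronic acid F5. This is joined to 21 by a room-temperature Chan–Lam coupling (Cu(OAc)2, pyridine, CH2Cl2), where C–O bond formation occurs from trivalent copper without heating.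

**Step 9.** Hydrogen uptake may not stop at the enol ether, or the propargylic C–O bond may be hydrogenolysed, on a substrate that also cannot be warmed. The fallback avoids the alkyne and also bypasses steps 7 and 8; it sets out from 9 and returns at 18. Transfer vinylation of 9 with vinyl acetate ([Ir(cod)Cl]2, Na2CO3, toluene, 100 °C) gives the ABC vinyl ether F6. One equivalent of Br2 at −78 °C gives the 1,2-dibromoethyl ether F7, and Et3N removes HBr to give the (Z)-2-bromovinyl ether F8. Bromine–lithium exchange with t-BuLi at −78 °C gives the (Z)-vinyllithium F9, which is added to 13 and methylated with MeOTf in the flask to give 18. This path was not chosen first because bromine may attack ring A and because F9 can lose phenoxide.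

**Step 13 (and its twin, step 11).** Divalent copper may oxidise bromophenol 4 by one electron (phenoxyl coupling, quinone formation), and the boronic acid may suffer protodeboronation or homocoupling. The fallback gives up the separate EFG fragment and grows the chain on the tetramer with the reactions of steps 3 to 6; it sets out from 21 and returns at 28. Ullmann coupling of 21 with 5 gives the ABCDE benzyl ether F10, and hydrogenolysis gives the ABCDE phenol F11. A second coupling with 5 gives the ABCDEF benzyl ether F12, and hydrogenolysis gives the ABCDEF phenol F13. A last Ullmann coupling with the bromide F1 already named closes ring G to give 28. This costs two more steps in the longest sequence.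

**Step 15.** Cleavage of seventeen ethers may stop short, and the free polyphenol may oxidise during isolation, leaving a mixture of polar phenols that cannot be separated. The fallback isolates through a stable derivative; it sets out from 28 and returns at 30. The crude product of the BBr3 cleavage is acetylated at once (Ac2O, pyridine) to the heptadecaacetate F14. This is purified on silica, where under-cleaved material separates, and is deacetylated by acidic methanolysis (HCl in MeOH, argon) to give 30.

## Further compounds

F1 | step 10 | 5-bromo-1,2,3-trimethoxybenzene | COc1cc(Br)cc(OC)c1OC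
F2 | step 10 | 6-bromo-2,3,4-trimethoxybenzaldehyde | COc1cc(Br)c(C=O)c(OC)c1OC
F3 | step 10 | ABCD aldehyde, 6-(ABC-oxy)-2,3,4-trimethoxybenzaldehyde | COc1cc(Oc2c(OC)cc(Oc3c(OC)cc(Oc4c(OC)cc(OC)cc4OC)cc3OC)cc2OC)c(C=O)c(OC)c1OC
F4 | step 10 | ABCD formate, 6-(ABC-oxy)-2,3,4-trimethoxyphenyl formate | COc1cc(Oc2c(OC)cc(Oc3c(OC)cc(Oc4c(OC)cc(OC)cc4OC)cc3OC)cc2OC)c(OC=O)c(OC)c1OC
F5 | step 14 | EFG boronic acid, [4-[3,5-dimethoxy-4-(3,4,5-trimethoxyphenoxy)phenoxy]-3,5-dimethoxyphenyl]boronic acid | COc1cc(Oc2c(OC)cc(Oc3c(OC)cc(B(O)O)cc3OC)cc2OC)cc(OC)c1OC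
F6 | step 9 | ABC vinyl ether, (ABC-oxy)ethene | C=COc1c(OC)cc(Oc2c(OC)cc(Oc3c(OC)cc(OC)cc3OC)cc2OC)cc1OC
F7 | step 9 | racemic 1,2-dibromo-1-(ABC-oxy)ethane | BrCC(Br)Oc1c(OC)cc(Oc2c(OC)cc(Oc3c(OC)cc(OC)cc3OC)cc2OC)cc1OC
F8 | step 9 | (Z)-1-bromo-2-(ABC-oxy)ethene | Br/C=C\Oc1c(OC)cc(Oc2c(OC)cc(Oc3c(OC)cc(OC)cc3OC)cc2OC)cc1OC
F9 | step 9 | [(Z)-2-(ABC-oxy)ethenyl]lithium | [Li]/C=C\Oc1c(OC)cc(Oc2c(OC)cc(Oc3c(OC)cc(OC)cc3OC)cc2OC)cc1OC
F10 | step 13 | ABCDE benzyl ether (28 cut after ring E, E-C4 oxygen as OBn) | COc1cc(OC)c(Oc2cc(OC)c(Oc3cc(OC)c(Oc4cc(OC)c(OC)c(OC)c4Oc4cc(OC)c(OCc5ccccc5)c(OC)c4)c(OC)c3)c(OC)c2)c(OC)c1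
F11 | step 13 | ABCDE phenol (E-C4 oxygen as OH) | COc1cc(OC)c(Oc2cc(OC)c(Oc3cc(OC)c(Oc4cc(OC)c(OC)c(OC)c4Oc4cc(OC)c(O)c(OC)c4)c(OC)c3)c(OC)c2)c(OC)c1
F12 | step 13 | ABCDEF benzyl ether (F-C4 oxygen as OBn) | COc1cc(OC)c(Oc2cc(OC)c(Oc3cc(OC)c(Oc4cc(OC)c(OC)c(OC)c4Oc4cc(OC)c(Oc5cc(OC)c(OCc6ccccc6)c(OC)c5)c(OC)c4)c(OC)c3)c(OC)c2)c(OC)c1
F13 | step 13 | ABCDEF phenol (F-C4 oxygen as OH) | COc1cc(OC)c(Oc2cc(OC)c(Oc3cc(OC)c(Oc4cc(OC)c(OC)c(OC)c4Oc4cc(OC)c(Oc5cc(OC)c(O)c(OC)c5)c(OC)c4)c(OC)c3)c(OC)c2)c(OC)c1
F14 | step 15 | heptadecaacetate of the target | CC(=O)Oc1cc(OC(C)=O)c(Oc2cc(OC(C)=O)c(Oc3cc(OC(C)=O)c(Oc4cc(OC(C)=O)c(OC(C)=O)c(OC(C)=O)c4Oc4cc(OC(C)=O)c(Oc5cc(OC(C)=O)c(Oc6cc(OC(C)=O)c(OC(C)=O)c(OC(C)=O)c6)c(OC(C)=O)c5)c(OC(C)=O)c4)c(OC(C)=O)c3)c(OC(C)=O)c2)c(OC(C)=O)c1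
A1 | alternative 1 | hexamethyl trimer acid with phenol head and carboxyl tail | COc1cc(Oc2c(OC)cc(Oc3c(OC)cc(C(=O)O)cc3OC)cc2OC)cc(OC)c1O
A2 | alternative 1 | syringic acid | COc1cc(C(=O)O)cc(OC)c1O
A3 | alternative 2 | heptamer with ring E as 3-hydroxy-5-ethoxy arene, other rings methylated | CCOc1cc(Oc2c(OC)c(OC)c(OC)cc2Oc2c(OC)cc(Oc3c(OC)cc(Oc4c(OC)cc(OC)cc4OC)cc3OC)cc2OC)cc(O)c1Oc1cc(OC)c(Oc2cc(OC)c(OC)c(OC)c2)c(OC)c1
A4 | alternative 2 | racemic 4-[3,5-dimethoxy-4-(3,4,5-trimethoxyphenoxy)phenoxy]-3-ethoxycyclobut-2-en-1-one | CCOC1=CC(=O)C1Oc1cc(OC)c(Oc2cc(OC)c(OC)c(OC)c2)c(OC)c1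
A5 | alternative 2 | ethynyl ether of the ABCD phenol | C#COc1c(OC)c(OC)c(OC)cc1Oc1c(OC)cc(Oc2c(OC)cc(Oc3c(OC)cc(OC)cc3OC)cc2OC)cc1OC
A6 | alternative 3 | heptamer with ring A as free triol and rings B to G methylated | Oc1cc(O)c(Oc2cc(OC)c(Oc3cc(OC)c(Oc4cc(OC)c(OC)c(OC)c4Oc4cc(OC)c(Oc5cc(OC)c(Oc6cc(OC)c(OC)c(OC)c6)c(OC)c5)c(OC)c4)c(OC)c3)c(OC)c2)c(O)c1
A7 | alternative 3 | methyl 6-aryloxy-3,5-dioxohexanoate carrying the methylated B-to-G hexamer | COC(=O)CC(=O)CC(=O)COc1cc(OC)c(Oc2cc(OC)c(Oc3cc(OC)c(OC)c(OC)c3Oc3cc(OC)c(Oc4cc(OC)c(Oc5cc(OC)c(OC)c(OC)c5)c(OC)c4)c(OC)c3)c(OC)c2)c(OC)c1
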